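Whichever substrate reacts, each molecule turned into product costs one reagent, so the reagent spent on the substrates counts the product formed. Against the two substrates together the reagent is the limiting reagent, since it is charged at 1.10 equiv of the left-handed substrate.

| flask | left-handed substrate | right-handed substrate | reagent | free catalyst | remark | time |
|---|---|---|---|---|---|---|
| Wednesday's | 0.70 M | 0.70 M | 1.1 equiv | 12 mol% | run made earlier |  |
| Sunday's | 1.1 M | 1.1 M | 1.1 equiv | 12 mol% | run made earlier |  |
| Monday's | 0.50 M | 0.50 M | 1.7 equiv | 12 mol% | run made earlier |  |
| flask | 0.50 M | 0.50 M | 1.10 equiv | 12 mol% |  | 30 min |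

- Wednesday's (time / min: right-handed substrate / %, left-handed substrate / %, left-handed product / %): 2.00: 47.5, 43.0, 3.9; 4.00: 45.9, 41.0, 6.1; 10.0: 46.2, 36.4, 13.0; 25.0: 42.2, 23.9, 20.8
- Sunday's (time / min: right-handed substrate / %, left-handed substrate / %, left-handed product / %): 2.00: 46.3, 41.1, 6.2; 4.00: 45.9, 40.0, 8.6; 10.0: 44.7, 29.1, 17.9; 25.0: 39.8, 19.0, 27.5
- Monday's (time / min: right-handed substrate / %, left-handed substrate / %, left-handed product / %): 6.00: 44.9, 39.2, 9.6; 12.0: 44.7, 32.7, 16.5; 20.0: 43.3, 26.8, 20.5; 25.0: 42.5, 24.7, 23.5

(scatter of a reading: 1 percentage point)

- free catalyst is single-handed; left-handed substrate and right-handed substrate are mirror images of each other, charged as a racemate, each of them at the stated concentration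

- whether the excess of right-handed substrate over left-handed substrate among what is left of the two reaches 99 % by 30 min (yes / no)
- the highest excess of right-handed substrate over left-handed substrate among what is left of the two up to 30 min

Turn the question round and ask what a yes demands. An excess of 99 % means that c(left-handed substrate) has fallen to 0.503 % of c(right-handed substrate). From Monday's last reading, taken at the dilution of this flask, I read a selectivity factor of 4.34, the ratio of the logarithms of what is left of each substrate. Holding that factor fixed, the right-handed substrate must fall to 20.5 % of its charge before the excess is reached. That sets the reagent bill, the reagent that the wanted excess costs per left-handed substrate charged, at 1.79 equiv, counting every substrate molecule gone as turned into product. This is more than the flask holds. To pay within its charge, the flask needs a factor of 49.0, which is 11.3 times my reading. My answer is therefore no.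

The forecast also says no, with a top of 27 %, working “with selectivity of about 5”, a factor that differs from mine.

The simulated flask gives no, with a top of 20.0 %, which is 7 percentage points below the forecast.

    reagent + free catalyst → spent catalyst B (k = 0.00420 M⁻¹ s⁻¹)
    free catalyst + right-handed substrate ⇌ catalyst intermediate B (K = 14.0 M⁻¹, k = 1.40 M⁻¹ s⁻¹)
    free catalyst → spent catalyst A (k = 0.00220 s⁻¹)
    reagent + catalyst intermediate B → free catalyst + right-handed product (k = 0.00260 M⁻¹ s⁻¹)
    free catalyst + left-handed substrate ⇌ catalyst intermediate A (K = 22.0 M⁻¹, k = 2.20 M⁻¹ s⁻¹)
    reagent + catalyst intermediate A → free catalyst + left-handed product (k = 0.0100 M⁻¹ s⁻¹)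

At 7.99 min this flask sends reagent through catalyst intermediate A at 5.0 times the rate through catalyst intermediate B, and at 30.0 min it still holds 57 % of its reagent. It has therefore used 0.471 equiv, about a quarter of the bill and less than its charge.

The neighbour with 4.40 equiv of reagent covers the bill, so its charge raises no objection. Its computed top is 58.3 %, though, and it has used 1.15 equiv by 30.0 min, less than the bill.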